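## The problem

Compound 25 is a benzophenone. Ring A carries four neighbouring substituents (prenyl on C1, the ketone carbon on C2, formyl on C3, hydroxyl on C4), and ring B is a 6-methyl-1,4-benzodioxane bound to the ketone through C8, the carbon next to the ring oxygen O1. Both aryl–carbonyl bonds are flanked by ortho substituents, and the one to ring A lies between prenyl and formyl, so the rings cannot be joined by an unhindered acylation, and the 1,2,3,4-pattern of ring A is not accessible by electrophilic substitution of a phenol. The only stereocentre is C2 of the dioxane (R), which bears the 2-hydroxypropan-2-yl group. It is remote from every other reacting site, so nothing in the molecule can set it and it can control nothing; it must come from a reagent-controlled reaction and then be carried unchanged. Any stereocentre that appears between the rings on the way is temporary, because that carbon ends as the ketone. The prenyl double bond rules out peracids, hydrogenation and hot strong acid; the aldehyde beside a phenol and a ketone rules out strong nucleophiles and bases late in the route; the tertiary alcohol should not meet ionising acid. The enabling feature is that C2 and C3 of ring A are neighbours and the oxygen on C4 stands beside C3. A 3-alkoxybenzyne whose triple bond spans C2 and C3 takes up a ketene unit in exactly this orientation, so the ketone carbon and the formyl carbon can enter together as the two non-aromatic carbons of a benzocyclobutenone.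

## Retrosynthesis

**From 25 to phthalide 22 (no skeletal bond cut).** Target 25 is traced through its doubly protected form 24 (MOM on the phenol, triethylsilyl on the tertiary alcohol) to diol 23 and then to the 3-arylphthalide 22. The aldehyde and the ketone are treated as the two oxidised arms of one lactone. Compared with carrying a free keto aldehyde through the synthesis, the lactone keeps both carbons at robust oxidation levels until the last two steps. The forward steps must reduce the lactone with hydride, oxidise both hydroxyls of 23 at once (Swern conditions, so that no lactol intervenes), and remove both protecting groups with dilute aqueous acid that spares prenyl.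

**From 22 to ketal 20 (one C–O bond cut).** The bond between the lactone oxygen and the benzhydryl carbon of 22 is cut, which leads to benzocyclobutenone 21 and, one step further back, its mixed silyl methyl ketal 20. This cut is preferred over opening the lactone at the acyl side because it converts the oxygen-bridged system into an all-carbon four-membered ring, the signature product of an aryne and a ketene acetal. The forward reaction needs an oxidant that inserts oxygen into a strained ketone without epoxidising prenyl, which points to alkaline peroxide, and it needs the doubly benzylic sp3 carbon to migrate in preference to the aryl carbon.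

**From 20 to 6 and 18 (two C–C bonds cut, the key disconnection).** Both bonds from ring A to the four-membered ring of 20 are cut: the bond from the ring A carbon next to prenyl to the methine carbon bearing ring B, and the bond from the neighbouring ring A carbon to the ketal carbon. This gives aryne 19, released from iodo triflate 6, and ketene silyl acetal 18. Against a stepwise union by aryl-metal addition or acylation, this cut makes the most hindered bond of the molecule with a high-energy intermediate. It also creates the contiguous substitution of ring A in the same event and splits the target into two fragments of similar size. The forward reaction must be regioselective: the nucleophilic carbon of 18 has to attack the aryne carbon remote from the MOM-oxy group although that carbon is flanked by prenyl.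

**From 6 to 1 (ring A).** The prenyl group of 6 is traced to the allyl group of triflate 5 (cross-metathesis), 5 to phenol 4, and the ring–allyl bond of 4 is cut by a Claisen transform to allyl ether 3, which comes from the mono-MOM ether 2 of 2-iodoresorcinol 1. The iodine of 1 is used three times: it blocks one ortho position so that the rearrangement of 3 can end only at C6, it is the exchangeable group that triggers aryne formation, and it places the triple bond beside the MOM-oxy group. Direct C-prenylation of 2 would be shorter but is less reliable in yield. The forward sequence needs only one selectivity that is not enforced by structure, the monoprotection of the symmetric diol 1.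

**From 18 to 14 (ring B side chain).** Ketene silyl acetal 18 is the O-silylated enolate of ester 17; 17 is the silyl ether of hydroxy ester 16; 16 is cut at the bond between its benzylic CH2 and the ester carbon and traced through 15 to aldehyde 14 (one-carbon homologation). The aldehyde is preferred to a halide at C8 because the formyl group is already needed in the preceding disconnection to tell the two catechol oxygens apart. The forward steps must homologate 14 without touching the tertiary alcohol and must mask that alcohol before enolisation.

**From 14 to 12 and 9 (dioxane ring, the stereocentre).** Two C–O bonds of 14 are cut: O4–CH2 and O1–C2. This gives 2,3-dihydroxy-5-methylbenzaldehyde 12 and the epoxy sulfonate 9, which is made from prenol 7 through epoxy alcohol 8 by Sharpless epoxidation. An epoxide is chosen over a carboxylate or an isopropenyl precursor because opening at its secondary carbon delivers the tertiary carbinol and the stereocentre in one step with a known stereochemical course (inversion). Aldehyde 12 comes from creosol 10 through 11 by ortho-formylation and demethylation. The forward reaction must alkylate O4 first and O1 second; the formyl group of 12, which deactivates the neighbouring phenoxide, is relied on for this.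

## Roads not taken

**Alternative 1: oxygen insertion into an anthrone.** The cut is the aryl–oxygen bond of a seven-membered lactone: a strong peracid would insert oxygen between C9 of the 1,8-dioxygenated 3-methylanthrone A2 and its ring B fusion carbon to give the dibenzo[b,e]oxepinone A1.
- Merits: A2 already holds the whole carbon skeleton of both rings and both one-carbon units, so no fragment union is needed. The insertion also delivers ring B as a catechol whose two oxygens are differentiated by construction, which is cleaner than the dianion alkylation relied on in step 9.
- Weak points: in A1 the oxidation levels are the reverse of those required. The lactone carbonyl must go down to the aldehyde and the diarylmethane CH2 up to the ketone, and a benzylic oxidation is hard to reconcile with prenyl. Prenyl itself is missing; it cannot be carried through a peracid step and would have to be placed late, para to the ring A oxygen, where no directing effect helps. The direction of insertion rests only on the protecting groups of the two rings, and anthrones are readily oxidised at C10. The dioxane and its stereocentre would be built last on an advanced catechol.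
- Comparison: this road reaches the diaryl skeleton in fewer steps, but the chosen plan installs prenyl early, ends at the correct oxidation levels and sets the stereocentre on a small fragment.

**Alternative 2: enantioconvergent allylic etherification for the dioxane.** The cut is the O1–C2 bond. Pd2(dba)3 (zerovalent palladium) with a chiral diaminocyclohexane-derived bis(2-diphenylphosphinobenzamide) ligand would ionise the allylic carbonate A4, and the ortho phenol would attack the internal allyl terminus to close the ring, giving bromide A3. A3 has the spatial arrangement of the target; its descriptor is S only because isopropenyl ranks below CH2O.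
- Merits: the stereocentre is set catalytically in the ring-forming step, and the bromide of A3 is a more versatile handle than the formyl group of 14. It would allow a one-step enolate arylation to the acetate where the chosen route needs steps 10 and 11; in this respect the alternative is better.
- Weak points: selectivity on a 2-methyl-substituted allyl complex is less predictable than the epoxidation of an allylic alcohol. The isopropenyl group must still be hydrated to the tertiary alcohol before prenyl is present. The catechol oxygens of A4 must be differentiated anyway. Above all, this disconnection solves only ring B and leaves the hindered ketone untouched.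
- Comparison: the chosen plan sets against it an epoxide of known absolute sense that gives the carbinol directly, and a key step aimed at the main difficulty.

**Alternative 3: carbonylative Suzuki coupling.** Both aryl–carbonyl bonds are cut. Iodide A6 and boronic acid A7 would be coupled under carbonylative conditions with [PdCl2(IPr)(3-chloropyridine)] (divalent palladium precatalyst with the bulky N-heterocyclic carbene IPr) to give the protected benzophenone A5.
- Merits: this is the most convergent plan. A5 is one deprotection from the target, whereas the chosen route needs five steps after its key step, and no redox adjustment is required; in step economy after the union it is clearly better.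
- Weak points: A6 already contains the full 1,2,3,4-pattern of ring A, with iodine between prenyl and the acetal carbon, so the regiochemical problem is only moved into its preparation. The iodide is flanked on both sides and the boronic acid A7 is ortho-alkoxy-substituted and electron-rich, so acyl transfer is slowed and direct biaryl coupling and protodeboronation compete.
- Comparison: the chosen plan sets against the shorter endgame that the aryne forms the hindered bond through a reactive intermediate and at the same time generates the contiguous pattern of ring A from the simple resorcinol 1.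

Key step: step 14

Assumption: 2-iodoresorcinol (1) is taken as a commercial material; it is otherwise available in one step by iodination of resorcinol in aqueous bicarbonate.

Remark on names: ring B is numbered in all names as in the target (O1 bound to the stereocentre C2, methyl on C6, the bond to the rest of the molecule on C8), also where a principal group would change the locants. Anionic or metalated forms of numbered compounds (phenoxides, enolates, the aryllithium of step 14) are treated as forms of the parent compound and carry no number.

## Route

Step 1
Reactants: 1 2-iodoresorcinol (2-iodobenzene-1,3-diol)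
Product: 2 2-iodo-3-(methoxymethoxy)phenol
Conditions: NaH (1.0 equiv), DMF, 0 °C; MeOCH2Cl (1.0 equiv), 0 °C to rt
Reagents that add atoms: chloromethyl methyl ether (MOMCl), COCCl
Why: Williamson O-alkylation of the monosodium salt of a symmetric diol; the two hydroxyls are equivalent, so only the degree of alkylation has to be controlled, and unreacted 1 and over-alkylated material are separable and can be recycled.

Step 2
Reactants: 2 2-iodo-3-(methoxymethoxy)phenol
Product: 3 1-(allyloxy)-2-iodo-3-(methoxymethoxy)benzene
Conditions: allyl bromide, K2CO3, acetone, reflux
Reagents that add atoms: allyl bromide, C=CCBr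
Why: Williamson ether synthesis on the only remaining phenol; aryl iodide and MOM acetal are inert to carbonate.

Step 3
Reactants: 3 1-(allyloxy)-2-iodo-3-(methoxymethoxy)benzene
Product: 4 6-allyl-2-iodo-3-(methoxymethoxy)phenol
Conditions: N,N-diethylaniline, 190 °C
Reagents that add atoms: none
Why: Aromatic Claisen rearrangement; the ortho position that carries iodine cannot re-aromatise, so the [3,3] shift should end only at C6, ortho to the new phenol and para to the MOM ether, and the basic solvent protects the acetal from the phenol that is formed.

Step 4
Reactants: 4 6-allyl-2-iodo-3-(methoxymethoxy)phenol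
Product: 5 6-allyl-2-iodo-3-(methoxymethoxy)phenyl trifluoromethanesulfonate
Conditions: Tf2O, pyridine, CH2Cl2, −20 to 0 °C
Reagents that add atoms: trifluoromethanesulfonic anhydride, O=S(=O)(OS(=O)(=O)C(F)(F)F)C(F)(F)F
Why: O-sulfonylation of a phenol; the anhydride is reactive enough for a phenol flanked on both sides, and the MOM acetal tolerates the pyridine-buffered medium at low temperature.

Step 5
Reactants: 5 6-allyl-2-iodo-3-(methoxymethoxy)phenyl trifluoromethanesulfonate
Product: 6 2-iodo-3-(methoxymethoxy)-6-(3-methylbut-2-en-1-yl)phenyl trifluoromethanesulfonate
Conditions: second-generation Grubbs catalyst RuCl2(=CHPh)(H2IMes)(PCy3) (5 mol %), 2-methyl-2-butene/CH2Cl2, 40 °C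
Reagents that add atoms: 2-methyl-2-butene, CC=C(C)C
Why: Olefin cross-metathesis of a terminal allyl arene with an excess of 2-methyl-2-butene, the standard conversion of allyl into prenyl; aryl iodide and triflate do not react with the ruthenium carbene, and the trisubstituted product re-enters the cycle only slowly.

Step 6
Reactants: 7 prenol (3-methylbut-2-en-1-ol)
Product: 9 (S)-(3,3-dimethyloxiran-2-yl)methyl 3-nitrobenzenesulfonate, via (S)-3,3-dimethylglycidol 8 (not isolated)
Conditions: Ti(OiPr)4 (5 mol %), L-(+)-diisopropyl tartrate (6 mol %), t-BuOOH, 4 Å molecular sieves, CH2Cl2, −20 °C; P(OMe)3; then 3-nitrobenzenesulfonyl chloride, Et3N, DMAP (cat.), −10 °C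
Reagents that add atoms: tert-butyl hydroperoxide, CC(C)(C)OO; 3-nitrobenzenesulfonyl chloride, O=S(=O)(Cl)c1cccc(c1)[N+](=O)[O-]
Why: Sharpless asymmetric epoxidation with sulfonylation of the water-soluble epoxy alcohol in the same flask; the titanium–L-(+)-tartrate catalyst delivers oxygen to the face of the allylic alcohol that gives the (2S)-epoxide, the only stereocentre-setting event of the route, and the sulfonate is expected to be crystalline so that its enantiomeric purity can be raised by recrystallisation.

Step 7
Reactants: 10 creosol (2-methoxy-4-methylphenol)
Product: 11 2-hydroxy-3-methoxy-5-methylbenzaldehyde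
Conditions: MgCl2, Et3N, (CH2O)n, MeCN, reflux
Reagents that add atoms: paraformaldehyde (formaldehyde), C=O
Why: Magnesium-mediated ortho-formylation of a phenol (Casnati–Skattebøl type); the magnesium phenoxide delivers formaldehyde only ortho to oxygen, and C6 is the single free ortho position.

Step 8
Reactants: 11 2-hydroxy-3-methoxy-5-methylbenzaldehyde
Product: 12 2,3-dihydroxy-5-methylbenzaldehyde
Conditions: BBr3, CH2Cl2, −78 to 0 °C; H2O
Reagents that add atoms: none
Why: Lewis-acid cleavage of an aryl methyl ether, the usual way from 3-methoxysalicylaldehydes to 2,3-dihydroxybenzaldehydes; the aldehyde is released again when the boron chelate is hydrolysed.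

Step 9
Reactants: 12 2,3-dihydroxy-5-methylbenzaldehyde; 9 (S)-(3,3-dimethyloxiran-2-yl)methyl 3-nitrobenzenesulfonate
Product: 14 (R)-2-(2-hydroxypropan-2-yl)-6-methyl-2,3-dihydro-1,4-benzodioxine-8-carbaldehyde, via epoxy ether 13 (not isolated)
Conditions: NaH (2.1 equiv), DMSO, rt; 9, rt then 60 °C; aq. NH4Cl
Reagents that add atoms: none
Why: Regioselective O-alkylation of a catechol dianion followed by intramolecular epoxide opening: the phenoxide ortho to the formyl group (O1) is delocalised into the carbonyl, so the other phenoxide (O4) displaces the sulfonate at CH2 without touching the stereocentre. O1 then opens the epoxide at its secondary carbon in a 6-exo-tet SN2 reaction with inversion, which turns the (S)-epoxide into the (R)-dioxane and releases the tertiary alkoxide; attack at the quaternary epoxide carbon is not expected under basic conditions.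

Step 10
Reactants: 14 (R)-2-(2-hydroxypropan-2-yl)-6-methyl-2,3-dihydro-1,4-benzodioxine-8-carbaldehyde
Product: 15 (R)-2-{6-methyl-8-[2-(methylsulfanyl)-2-(methylsulfinyl)ethenyl]-2,3-dihydro-1,4-benzodioxin-2-yl}propan-2-ol (mixture of alkene and sulfoxide isomers)
Conditions: MeS(O)CH2SMe, benzyltrimethylammonium hydroxide (cat.), THF, reflux
Reagents that add atoms: methyl (methylsulfinyl)methyl sulfide, CS(=O)CSC
Why: Knoevenagel-type condensation of an aromatic aldehyde with the formaldehyde dithioacetal S-oxide, the first half of the established one-carbon homologation of an aryl aldehyde to an arylacetic ester; alkene geometry and sulfoxide configuration are immaterial.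

Step 11
Reactants: 15 (R)-2-{6-methyl-8-[2-(methylsulfanyl)-2-(methylsulfinyl)ethenyl]-2,3-dihydro-1,4-benzodioxin-2-yl}propan-2-ol
Product: 16 methyl 2-[(R)-2-(2-hydroxypropan-2-yl)-6-methyl-2,3-dihydro-1,4-benzodioxin-8-yl]acetate
Conditions: HCl, MeOH, rt to 40 °C
Reagents that add atoms: methanol, CO
Why: Acid-mediated methanolysis of the ketene dithioacetal S-oxide (Pummerer-type), which gives the methyl arylacetate and dimethyl disulfide; the tertiary alcohol lies next to an electron-withdrawing C–O bond and should not ionise under these conditions.

Step 12
Reactants: 16 methyl 2-[(R)-2-(2-hydroxypropan-2-yl)-6-methyl-2,3-dihydro-1,4-benzodioxin-8-yl]acetate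
Product: 17 methyl 2-{(R)-6-methyl-2-[2-(triethylsilyloxy)propan-2-yl]-2,3-dihydro-1,4-benzodioxin-8-yl}acetate
Conditions: Et3SiOTf, 2,6-lutidine, CH2Cl2, −78 to 0 °C
Reagents that add atoms: triethylsilyl trifluoromethanesulfonate, CC[Si](CC)(CC)OS(=O)(=O)C(F)(F)F
Why: Silylation of a tertiary alcohol with a silyl triflate and a hindered pyridine base; the hydroxyl has to be masked before the ester is enolised and the aryne is generated with an alkyllithium.

Step 13
Reactants: 17 methyl 2-{(R)-6-methyl-2-[2-(triethylsilyloxy)propan-2-yl]-2,3-dihydro-1,4-benzodioxin-8-yl}acetate
Product: 18 tert-butyl[(1-methoxy-2-{(R)-6-methyl-2-[2-(triethylsilyloxy)propan-2-yl]-2,3-dihydro-1,4-benzodioxin-8-yl}ethenyl)oxy]dimethylsilane (ketene methyl tert-butyldimethylsilyl acetal; double-bond isomers)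
Conditions: LiN(iPr)2, THF, −78 °C; t-BuMe2SiCl, DMPU, −78 °C to rt; pentane, filtration
Reagents that add atoms: tert-butyldimethylsilyl chloride, CC(C)(C)[Si](C)(C)Cl
Why: O-silylation of an ester lithium enolate in the presence of a polar cosolvent gives the ketene silyl acetal; the arylacetate enolises cleanly at −78 °C, the double-bond geometry is irrelevant, and the moisture-sensitive product is used after a non-aqueous work-up.

Step 14
Reactants: 6 2-iodo-3-(methoxymethoxy)-6-(3-methylbut-2-en-1-yl)phenyl trifluoromethanesulfonate; 18 ketene methyl tert-butyldimethylsilyl acetal of ester 17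
Product: 20 7-(tert-butyldimethylsilyloxy)-7-methoxy-5-(methoxymethoxy)-2-(3-methylbut-2-en-1-yl)-8-{(R)-6-methyl-2-[2-(triethylsilyloxy)propan-2-yl]-2,3-dihydro-1,4-benzodioxin-8-yl}bicyclo[4.2.0]octa-1,3,5-triene (benzocyclobutenone mixed silyl methyl ketal; diastereomer mixture at C7 and C8), via aryne 19 (not isolated)
Conditions: 18 (1.5 equiv), n-BuLi (1.1 equiv), Et2O, −78 °C
Reagents that add atoms: none
Why: Iodine–lithium exchange at −78 °C followed by loss of lithium triflate releases aryne 19 in the presence of the ketene silyl acetal. The nucleophilic carbon of 18 attacks the aryne carbon remote from the MOM-oxy group, the one next to prenyl, and the aryl anion so formed, which sits beside the C–O bond, closes on the silyloxy(methoxy)carbenium carbon; this stepwise polar [2+2] cycloaddition of 3-alkoxybenzynes with ketene silyl acetals is the closest known reaction type and is applied here to a more hindered pair. The four-membered ring closes in the second event by a 4-exo-trig attack of the aryl anion on the oxocarbenium ion. Two stereocentres arise, the methine carbon bearing ring B and the ketal carbon; neither is controlled, since the (R) centre of 18 is too remote, and neither needs to be, because the ketal carbon becomes a carbonyl in step 15 and the methine carbon becomes the ketone in step 18. The selectivity the step needs is regiochemical: the inductively withdrawing MOM-oxy group polarises the triple bond and stabilises the anion developing at the adjacent carbon, which should override the steric bias of the flanking prenyl group. Exchange at iodine is faster than attack of n-BuLi on the silyl acetal, the silyl ether or the MOM group, and the excess of 18 is meant to outrun addition of the alkyllithium to the aryne; excess 18 is recoverable as 17.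

Step 15
Reactants: 20 benzocyclobutenone mixed silyl methyl ketal
Product: 21 5-(methoxymethoxy)-2-(3-methylbut-2-en-1-yl)-8-{(R)-6-methyl-2-[2-(triethylsilyloxy)propan-2-yl]-2,3-dihydro-1,4-benzodioxin-8-yl}bicyclo[4.2.0]octa-1,3,5-trien-7-one (epimers at C8)
Conditions: Bu4NF, AcOH, THF, 0 °C
Reagents that add atoms: none
Why: Fluoride cleaves the Si–O bond of the mixed ketal and the hemiketal collapses to the strained ketone with loss of methanol; acetic acid buffers the methoxide, which could otherwise open the four-membered ring, and the tertiary triethylsilyl ether should survive the short exposure at 0 °C (its partial loss would not harm the following steps).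

Step 16
Reactants: 21 2-aryl benzocyclobutenone
Product: 22 7-(methoxymethoxy)-4-(3-methylbut-2-en-1-yl)-3-{(R)-6-methyl-2-[2-(triethylsilyloxy)propan-2-yl]-2,3-dihydro-1,4-benzodioxin-8-yl}-2-benzofuran-1(3H)-one (3-arylphthalide; epimers at C3)
Conditions: 30% aq. H2O2, LiOH, THF–H2O, 0 °C; pH 5 phosphate buffer
Reagents that add atoms: hydrogen peroxide, OO
Why: Baeyer–Villiger oxidation of a strained cyclobutanone by hydroperoxide anion; ring strain lets the peroxide adduct rearrange at 0 °C, and the doubly benzylic sp3 carbon is expected to migrate in preference to the ring A sp2 carbon, giving the phthalide and not the isomeric benzofuranone. The nucleophilic oxidant leaves the prenyl double bond untouched, where a peracid would epoxidise it.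

Step 17
Reactants: 22 3-arylphthalide
Product: 23 [2-(hydroxymethyl)-3-(methoxymethoxy)-6-(3-methylbut-2-en-1-yl)phenyl]{(R)-6-methyl-2-[2-(triethylsilyloxy)propan-2-yl]-2,3-dihydro-1,4-benzodioxin-8-yl}methanol (epimers at the carbinol carbon)
Conditions: LiAlH4, THF, 0 °C to rt; H2O, aq. NaOH
Reagents that add atoms: none
Why: Hydride reduction of a lactone to the 1,4-diol; MOM acetal, silyl ether and the isolated olefin are inert to LiAlH4.

Step 18
Reactants: 23 diol
Product: 24 2-(methoxymethoxy)-5-(3-methylbut-2-en-1-yl)-6-({(R)-6-methyl-2-[2-(triethylsilyloxy)propan-2-yl]-2,3-dihydro-1,4-benzodioxin-8-yl}carbonyl)benzaldehyde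
Conditions: (COCl)2, DMSO, CH2Cl2, −78 °C; Et3N, −78 to 0 °C
Reagents that add atoms: none
Why: Swern oxidation; both hydroxyls are converted into alkoxysulfonium ions before the base is added, so aldehyde and ketone are formed together and the hydroxy aldehyde that would close to a lactol is never present. The temporary stereocentre at the carbinol carbon is erased here.

Step 19
Reactants: 24 protected keto aldehyde
Product: 25 2-hydroxy-6-{[(R)-2-(2-hydroxypropan-2-yl)-6-methyl-2,3-dihydro-1,4-benzodioxin-8-yl]carbonyl}-5-(3-methylbut-2-en-1-yl)benzaldehyde (target)
Conditions: 2 M aq. HCl, THF, rt to 40 °C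
Reagents that add atoms: none
Why: Acid hydrolysis of the aryl MOM acetal, which is assisted by the ortho formyl group that hydrogen-bonds the phenol being released, and of the tertiary triethylsilyl ether. Aqueous instead of alcoholic acid avoids acetal formation at the keto aldehyde, and dilute acid at this temperature should neither hydrate the prenyl olefin nor ionise the tertiary alcohol.

## Compound list

1 | 2-iodoresorcinol (2-iodobenzene-1,3-diol) | Oc1cccc(O)c1I | starting material
2 | 2-iodo-3-(methoxymethoxy)phenol | COCOc1cccc(O)c1I | intermediate
3 | 1-(allyloxy)-2-iodo-3-(methoxymethoxy)benzene | C=CCOc1cccc(OCOC)c1I | intermediate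
4 | 6-allyl-2-iodo-3-(methoxymethoxy)phenol | C=CCc1ccc(OCOC)c(I)c1O | intermediate
5 | 6-allyl-2-iodo-3-(methoxymethoxy)phenyl trifluoromethanesulfonate | C=CCc1ccc(OCOC)c(I)c1OS(=O)(=O)C(F)(F)F | intermediate
6 | 2-iodo-3-(methoxymethoxy)-6-(3-methylbut-2-en-1-yl)phenyl trifluoromethanesulfonate | CC(C)=CCc1ccc(OCOC)c(I)c1OS(=O)(=O)C(F)(F)F | intermediate
7 | prenol (3-methylbut-2-en-1-ol) | CC(C)=CCO | starting material
8 | (S)-(3,3-dimethyloxiran-2-yl)methanol ((S)-3,3-dimethylglycidol; not isolated) | CC1(C)O[C@H]1CO | intermediate
9 | (S)-(3,3-dimethyloxiran-2-yl)methyl 3-nitrobenzenesulfonate | CC1(C)O[C@H]1COS(=O)(=O)c1cccc(c1)[N+](=O)[O-] | intermediate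
10 | creosol (2-methoxy-4-methylphenol) | COc1cc(C)ccc1O | starting material
11 | 2-hydroxy-3-methoxy-5-methylbenzaldehyde | COc1cc(C)cc(C=O)c1O | intermediate
12 | 2,3-dihydroxy-5-methylbenzaldehyde | Cc1cc(O)c(O)c(C=O)c1 | intermediate
13 | 3-{[(S)-3,3-dimethyloxiran-2-yl]methoxy}-2-hydroxy-5-methylbenzaldehyde (present as its sodium phenoxide; not isolated) | CC1(C)O[C@H]1COc1cc(C)cc(C=O)c1O | intermediate
14 | (R)-2-(2-hydroxypropan-2-yl)-6-methyl-2,3-dihydro-1,4-benzodioxine-8-carbaldehyde | O=Cc1cc(C)cc2c1O[C@@H](C(C)(C)O)CO2 | intermediate
15 | (R)-2-{6-methyl-8-[2-(methylsulfanyl)-2-(methylsulfinyl)ethenyl]-2,3-dihydro-1,4-benzodioxin-2-yl}propan-2-ol (isomer mixture at the alkene and at sulfur) | CS(=O)C(SC)=Cc1cc(C)cc2c1O[C@@H](C(C)(C)O)CO2 | intermediate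
16 | methyl 2-[(R)-2-(2-hydroxypropan-2-yl)-6-methyl-2,3-dihydro-1,4-benzodioxin-8-yl]acetate | COC(=O)Cc1cc(C)cc2c1O[C@@H](C(C)(C)O)CO2 | intermediate
17 | methyl 2-{(R)-6-methyl-2-[2-(triethylsilyloxy)propan-2-yl]-2,3-dihydro-1,4-benzodioxin-8-yl}acetate | COC(=O)Cc1cc(C)cc2c1O[C@@H](C(C)(C)O[Si](CC)(CC)CC)CO2 | intermediate
18 | ketene methyl tert-butyldimethylsilyl acetal of 17 (double-bond isomers) | COC(O[Si](C)(C)C(C)(C)C)=Cc1cc(C)cc2c1O[C@@H](C(C)(C)O[Si](CC)(CC)CC)CO2 | intermediate
19 | 3-(methoxymethoxy)-6-(3-methylbut-2-en-1-yl)benzyne (not isolated) | CC(C)=CCC1=CC=C(OCOC)C#C1 | intermediate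
20 | benzocyclobutenone mixed silyl methyl ketal (bicyclo[4.2.0]octa-1,3,5-triene with OTBS and OMe on C7, ring B on C8, MOM-oxy on C5, prenyl on C2; diastereomer mixture at C7 and C8) | CC(C)=CCc1ccc(OCOC)c2c1C(c1cc(C)cc3c1O[C@@H](C(C)(C)O[Si](CC)(CC)CC)CO3)C2(OC)O[Si](C)(C)C(C)(C)C | intermediate
21 | 2-aryl benzocyclobutenone (bicyclo[4.2.0]octa-1,3,5-trien-7-one with ring B on C8, MOM-oxy on C5, prenyl on C2; epimers at C8) | CC(C)=CCc1ccc(OCOC)c2c1C(c1cc(C)cc3c1O[C@@H](C(C)(C)O[Si](CC)(CC)CC)CO3)C2=O | intermediate
22 | 7-(methoxymethoxy)-4-(3-methylbut-2-en-1-yl)-3-{(R)-6-methyl-2-[2-(triethylsilyloxy)propan-2-yl]-2,3-dihydro-1,4-benzodioxin-8-yl}-2-benzofuran-1(3H)-one (epimers at C3) | CC(C)=CCc1ccc(OCOC)c2c1C(c1cc(C)cc3c1O[C@@H](C(C)(C)O[Si](CC)(CC)CC)CO3)OC2=O | intermediate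
23 | [2-(hydroxymethyl)-3-(methoxymethoxy)-6-(3-methylbut-2-en-1-yl)phenyl]{(R)-6-methyl-2-[2-(triethylsilyloxy)propan-2-yl]-2,3-dihydro-1,4-benzodioxin-8-yl}methanol (epimers at the carbinol carbon) | CC(C)=CCc1ccc(OCOC)c(CO)c1C(O)c1cc(C)cc2c1O[C@@H](C(C)(C)O[Si](CC)(CC)CC)CO2 | intermediate
24 | 2-(methoxymethoxy)-5-(3-methylbut-2-en-1-yl)-6-({(R)-6-methyl-2-[2-(triethylsilyloxy)propan-2-yl]-2,3-dihydro-1,4-benzodioxin-8-yl}carbonyl)benzaldehyde | CC(C)=CCc1ccc(OCOC)c(C=O)c1C(=O)c1cc(C)cc2c1O[C@@H](C(C)(C)O[Si](CC)(CC)CC)CO2 | intermediate
25 | 2-hydroxy-6-{[(R)-2-(2-hydroxypropan-2-yl)-6-methyl-2,3-dihydro-1,4-benzodioxin-8-yl]carbonyl}-5-(3-methylbut-2-en-1-yl)benzaldehyde | CC(C)=CCc1ccc(O)c(C=O)c1C(=O)c1cc(C)cc2c1O[C@@H](C(C)(C)O)CO2 | target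

## Step count and risks

Total: 19 steps. Longest linear sequence: 13 steps (10 to 25, steps 7 to 13 and 14 to 19). The ring A branch (1 to 6, steps 1 to 5) joins at step 14 and the epoxide branch (7 to 9, step 6) joins at step 9.

**Step 14 (key step).** Most likely to go wrong: slow or misdirected carbon–carbon bond formation. The ketene acetal carbon carries an ortho-substituted aryl group and must attack the aryne carbon flanked by prenyl, so several processes may compete: addition of n-BuLi to the aryne, an intramolecular ene reaction of the aryne with the prenyl group, attack at the other aryne carbon (loss of regiocontrol), and protonation of the aryl anion before ring closure. Fallback without an aryne, setting out from 6 and 14 and returning at 22: palladium-catalysed methoxycarbonylation of the C–I bond of 6 (PdCl2(PPh3)2 (divalent palladium precatalyst), carbon monoxide, MeOH, Et3N, 50 °C; with a triphenylphosphine catalyst the iodide reacts before the triflate) would give methyl 6-(methoxymethoxy)-3-(3-methylbut-2-en-1-yl)-2-(trifluoromethylsulfonyloxy)benzoate F1. Silylation of 14 (Et3SiOTf, 2,6-lutidine) would give (R)-6-methyl-2-[2-(triethylsilyloxy)propan-2-yl]-2,3-dihydro-1,4-benzodioxine-8-carbaldehyde F2. A Nozaki–Hiyama–Kishi reaction of F1 with F2 (CrCl2 (divalent chromium), catalytic NiCl2 (divalent nickel), DMF) would add the arylchromium species to the aldehyde, and the alkoxide would close on the neighbouring ester to give phthalide 22; steps 15 and 16 would then not be needed.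

**Step 16.** Most likely to go wrong: base-induced cleavage of the strained ketone (fragmentation to the doubly benzylic carbanion instead of oxygen insertion), or migration of the ring A aryl carbon, which would lead to a benzofuranone. Fallback that turns the cleavage to use, setting out from 21 and returning at 22: NaOMe in MeOH would open the four-membered ring in a Haller–Bauer-type cleavage to methyl 6-(methoxymethoxy)-3-(3-methylbut-2-en-1-yl)-2-({(R)-6-methyl-2-[2-(triethylsilyloxy)propan-2-yl]-2,3-dihydro-1,4-benzodioxin-8-yl}methyl)benzoate F3. LiN(iPr)2 at −78 °C would remove the doubly benzylic proton ortho to the ester, and oxygenation of this anion with 2-(phenylsulfonyl)-3-phenyloxaziridine would give an alkoxide that lactonises to 22.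

**Step 9.** Most likely to go wrong: incomplete regiocontrol in the first alkylation (reaction at O1 would end in the regioisomeric dioxane) or sluggish ring closure by the deactivated phenoxide. Fallback in which O1 is locked in a lactone, setting out from 11 and returning at 16: condensation of 11 with methyl (methylsulfinyl)methyl sulfide as in step 10 would give 2-methoxy-4-methyl-6-[2-(methylsulfanyl)-2-(methylsulfinyl)ethenyl]phenol F4. Acid methanolysis and lactonisation (HCl, MeOH; then TsOH, toluene, reflux) would give 7-methoxy-5-methyl-1-benzofuran-2(3H)-one F5, and BBr3 would give 7-hydroxy-5-methyl-1-benzofuran-2(3H)-one F6, in which only O4 is free. Alkylation with 9 (K2CO3, DMF) would give 7-{[(S)-3,3-dimethyloxiran-2-yl]methoxy}-5-methyl-1-benzofuran-2(3H)-one F7. NaOMe in MeOH would then open the lactone to the methyl ester and release the O1 phenoxide, which closes the dioxane by the same 6-exo epoxide opening to give 16.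

**Step 3.** Most likely to go wrong: thermal loss of iodine or of the MOM group at 190 °C, or migration of the allyl group past the blocked ortho position. Fallback that avoids the sigmatropic step, setting out from 2 and returning at 6: the sodium phenoxide of 2 (NaH, toluene) would be C-alkylated with prenyl bromide at its only free ortho position to give 2-iodo-3-(methoxymethoxy)-6-(3-methylbut-2-en-1-yl)phenol F8, which would be triflated as in step 4 to give 6. This is two steps shorter, but O-alkylation competes, which is why it is not the first choice.

## Further compounds

F1 | step 14 | methyl 6-(methoxymethoxy)-3-(3-methylbut-2-en-1-yl)-2-(trifluoromethylsulfonyloxy)benzoate | COC(=O)c1c(OCOC)ccc(CC=C(C)C)c1OS(=O)(=O)C(F)(F)F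
F2 | step 14 | (R)-6-methyl-2-[2-(triethylsilyloxy)propan-2-yl]-2,3-dihydro-1,4-benzodioxine-8-carbaldehyde | O=Cc1cc(C)cc2c1O[C@@H](C(C)(C)O[Si](CC)(CC)CC)CO2
F3 | step 16 | methyl 6-(methoxymethoxy)-3-(3-methylbut-2-en-1-yl)-2-({(R)-6-methyl-2-[2-(triethylsilyloxy)propan-2-yl]-2,3-dihydro-1,4-benzodioxin-8-yl}methyl)benzoate | COC(=O)c1c(OCOC)ccc(CC=C(C)C)c1Cc1cc(C)cc2c1O[C@@H](C(C)(C)O[Si](CC)(CC)CC)CO2
F4 | step 9 | 2-methoxy-4-methyl-6-[2-(methylsulfanyl)-2-(methylsulfinyl)ethenyl]phenol | CS(=O)C(SC)=Cc1cc(C)cc(OC)c1O
F5 | step 9 | 7-methoxy-5-methyl-1-benzofuran-2(3H)-one | O=C1Cc2cc(C)cc(OC)c2O1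
F6 | step 9 | 7-hydroxy-5-methyl-1-benzofuran-2(3H)-one | O=C1Cc2cc(C)cc(O)c2O1
F7 | step 9 | 7-{[(S)-3,3-dimethyloxiran-2-yl]methoxy}-5-methyl-1-benzofuran-2(3H)-one | CC1(C)O[C@H]1COc1cc(C)cc2CC(=O)Oc12
F8 | step 3 | 2-iodo-3-(methoxymethoxy)-6-(3-methylbut-2-en-1-yl)phenol | CC(C)=CCc1ccc(OCOC)c(I)c1O
A1 | alternative 1 | 4-(benzyloxy)-2-methyl-6-oxo-6,11-dihydrodibenzo[b,e]oxepin-7-yl 2,2-dimethylpropanoate | O=C1Oc2c(OCc3ccccc3)cc(C)cc2Cc2cccc(OC(=O)C(C)(C)C)c12
A2 | alternative 1 | 8-(benzyloxy)-6-methyl-9-oxo-9,10-dihydroanthracen-1-yl 2,2-dimethylpropanoate | O=C1c2c(OCc3ccccc3)cc(C)cc2Cc2cccc(OC(=O)C(C)(C)C)c12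
A3 | alternative 2 | (S)-8-bromo-6-methyl-2-(prop-1-en-2-yl)-2,3-dihydro-1,4-benzodioxine | Brc1cc(C)cc2c1O[C@@H](C(C)=C)CO2
A4 | alternative 2 | (E)-4-(3-bromo-2-hydroxy-5-methylphenoxy)-2-methylbut-2-en-1-yl methyl carbonate | COC(=O)OC/C(C)=C/COc1cc(C)cc(Br)c1O
A5 | alternative 3 | [2-(dimethoxymethyl)-3-(methoxymethoxy)-6-(3-methylbut-2-en-1-yl)phenyl][(R)-2-(2-hydroxypropan-2-yl)-6-methyl-2,3-dihydro-1,4-benzodioxin-8-yl]methanone | CC(C)=CCc1ccc(OCOC)c(C(OC)OC)c1C(=O)c1cc(C)cc2c1O[C@@H](C(C)(C)O)CO2
A6 | alternative 3 | 2-(dimethoxymethyl)-3-iodo-1-(methoxymethoxy)-4-(3-methylbut-2-en-1-yl)benzene | CC(C)=CCc1ccc(OCOC)c(C(OC)OC)c1I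
A7 | alternative 3 | [(R)-2-(2-hydroxypropan-2-yl)-6-methyl-2,3-dihydro-1,4-benzodioxin-8-yl]boronic acid | OB(O)c1cc(C)cc2c1O[C@@H](C(C)(C)O)CO2
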